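**Plan**
- Retrosynthetic cuts, in order: the fourteen O–methyl bonds and the ester on ring A; the bond between positions 1 and 2 of ring A; in the open seven-carbon chain, the bond between chain carbons 4 and 5 and the bond between the aryl oxygen and its CH2 group; then the five diaryl ether bonds between rings B to G, each cut between a flanked oxygen and an unhindered aryl carbon.
- Forward: rings G and F (identically D and C) are joined first as one dimer bromide that is used twice, once extended to the GFE boronic acid and once hydroxylated at position 2 of ring D. Their union gives the pentamer, ring B is added, its bromine becomes the hydroxyl at position 1 of ring B, the chain is built on that oxygen, and ring A closes last.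
- Enabling feature: ring A is a phloroglucinol whose position 4, bonded to the ether oxygen on position 1 of ring B, lies between the hydroxyl-bearing positions 3 and 5. These three carbons are carbons 3, 4 and 5 of a 4-aryloxy-3,5-dioxoheptanedioate, whose carbon 2 becomes position 2 of ring A and whose ester carbon 7 becomes position 1.
- Stereochemistry: the target has no stereocentre; only regiochemistry matters, and it follows from the symmetry of the dimer bromide and of the dioxo diester.

Key step: step 15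

Remarks on the chemistry:
- Ring letters follow the chain of ether oxygens: position 4 of ring A to position 1 of ring B, position 4 of ring B to position 1 of ring C, position 4 of ring C to position 1 of ring D, position 2 of ring D to position 1 of ring E, position 4 of ring E to position 1 of ring F, and position 4 of ring F to position 1 of ring G. "Ar" is the permethylated BCDEFG aryl group, i.e. the hexamer phenol of step 10 without its hydroxyl.
- 3,4,5-Trimethoxyphenylboronic acid, 4-bromo-2,6-dimethoxyphenol, methyl 4-chloroacetoacetate and methyl malonyl chloride are taken as commercial.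
- The silyl enol ethers of steps 12 to 14 are expected as mixtures of double-bond isomers (the one formed in step 14 also racemic at the aryloxy carbon). This is erased on hydrolysis, so their SMILES carry no stereodescriptors.

Step 1
Reactants: 1 3,4,5-trimethoxyphenylboronic acid; 2 4-bromo-2,6-dimethoxyphenol
Product: 3 5-bromo-1,3-dimethoxy-2-(3,4,5-trimethoxyphenoxy)benzene (dimer bromide; serves as G–F and as D–C)
Conditions: Cu(OAc)2 (1.5 equiv), pyridine (5 equiv), 4 Å MS, CH2Cl2, dry air, 25 °C
Reagents that add atoms: none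
Why: Chan–Lam O-arylation should join a boronic acid without ortho substituents to a 2,6-disubstituted phenol at room temperature and leave the aryl bromide untouched.

Step 2
Reactants: 3 dimer bromide
Product: 6 [3,5-dimethoxy-4-(3,4,5-trimethoxyphenoxy)phenyl]boronic acid, via dimer aryllithium 4 (not isolated), via dimer lithium triisopropoxyborate 5 (not isolated)
Conditions: n-BuLi (1.05 equiv), THF, −78 °C; B(OiPr)3, −78 → 0 °C; 1 M HCl
Reagents that add atoms: triisopropyl borate CC(C)OB(OC(C)C)OC(C)C; water O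
Why: Bromine–lithium exchange, borate trapping and hydrolysis is the standard conversion of an aryl bromide into the arylboronic acid, and the methyl and diaryl ethers are inert to n-BuLi at −78 °C.

Step 3
Reactants: 6 dimer boronic acid; 2 4-bromo-2,6-dimethoxyphenol (in excess)
Product: 7 5-bromo-2-[3,5-dimethoxy-4-(3,4,5-trimethoxyphenoxy)phenoxy]-1,3-dimethoxybenzene (GFE bromide)
Conditions: Cu(OAc)2 (1.5 equiv), pyridine (5 equiv), 4 Å MS, CH2Cl2, dry air, 25 °C
Reagents that add atoms: none
Why: The same Chan–Lam coupling should repeat, since the new boronic acid again has two free ortho positions and the phenol is the same partner as in step 1.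

Step 4
Reactants: 7 GFE bromide
Product: 10 {4-[3,5-dimethoxy-4-(3,4,5-trimethoxyphenoxy)phenoxy]-3,5-dimethoxyphenyl}boronic acid (GFE boronic acid), via trimer aryllithium 8 (not isolated), via trimer lithium triisopropoxyborate 9 (not isolated)
Conditions: n-BuLi (1.05 equiv), THF, −78 °C; B(OiPr)3, −78 → 0 °C; 1 M HCl
Reagents that add atoms: triisopropyl borate CC(C)OB(OC(C)C)OC(C)C; water O
Why: Lithiation–borylation as in step 2, with fast exchange at bromine outrunning any ring deprotonation at −78 °C.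

Step 5
Reactants: 3 dimer bromide
Product: 12 6-(4-bromo-2,6-dimethoxyphenoxy)-2,3,4-trimethoxybenzaldehyde, via iminium chloride 11 (not isolated)
Conditions: POCl3 (1.5 equiv), DMF, 0 → 70 °C; then H2O, 25 °C
Reagents that add atoms: N,N-dimethylformamide CN(C)C=O; water O
Why: Vilsmeier–Haack formylation should go to the trimethoxyphenoxy ring, the only one with a phloroglucinol-type 1,3,5-oxygen pattern and with two equivalent free positions, as in the known formylation of 1,2,3,5-tetramethoxybenzene, while the brominated ring is less activated.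

Step 6
Reactants: 12 dimer aldehyde
Product: 14 6-(4-bromo-2,6-dimethoxyphenoxy)-2,3,4-trimethoxyphenol (ring D phenol), via aryl formate 13 (not isolated)
Conditions: mCPBA (1.3 equiv), CH2Cl2, 0 → 25 °C; then K2CO3 (cat.), MeOH, 25 °C
Reagents that add atoms: mCPBA OOC(=O)c1cccc(Cl)c1
Why: Baeyer–Villiger oxidation of an electron-rich benzaldehyde proceeds by aryl migration to the formate, and methanolysis should free the hydroxyl at position 2 of ring D.

Step 7
Reactants: 10 GFE boronic acid (1.5 equiv); 14 ring D phenol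
Product: 15 1-(4-bromo-2,6-dimethoxyphenoxy)-2-{4-[3,5-dimethoxy-4-(3,4,5-trimethoxyphenoxy)phenoxy]-3,5-dimethoxyphenoxy}-3,4,5-trimethoxybenzene (pentamer bromide)
Conditions: Cu(OAc)2 (2 equiv), pyridine (5 equiv), 4 Å MS, CH2Cl2, dry air, 25 °C
Reagents that add atoms: none
Why: Chan–Lam coupling tolerates phenols flanked on both sides (here methoxy and aryloxy) and the aryl bromide, so the ether between ring D and ring E should form without touching ring C.

Step 8
Reactants: 15 pentamer bromide
Product: 18 pentamer boronic acid (15 with B(OH)2 in place of Br on ring C), via pentamer aryllithium 16 (not isolated), via pentamer lithium triisopropoxyborate 17 (not isolated)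
Conditions: n-BuLi (1.05 equiv), THF, −78 °C; B(OiPr)3, −78 → 0 °C; 1 M HCl
Reagents that add atoms: triisopropyl borate CC(C)OB(OC(C)C)OC(C)C; water O
Why: Lithiation–borylation as in steps 2 and 4, run with a short lithiation time so that the aryllithium is trapped before any proton transfer between rings.

Step 9
Reactants: 18 pentamer boronic acid; 2 4-bromo-2,6-dimethoxyphenol (in excess)
Product: 19 1-[4-(4-bromo-2,6-dimethoxyphenoxy)-2,6-dimethoxyphenoxy]-2-{4-[3,5-dimethoxy-4-(3,4,5-trimethoxyphenoxy)phenoxy]-3,5-dimethoxyphenoxy}-3,4,5-trimethoxybenzene (hexamer bromide)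
Conditions: Cu(OAc)2 (1.5 equiv), pyridine (5 equiv), 4 Å MS, CH2Cl2, dry air, 25 °C
Reagents that add atoms: none
Why: Third use of the same Chan–Lam coupling with the same phenol, which adds ring B through its flanked oxygen and keeps the bromine of ring B as the handle for the last oxygen.

Step 10
Reactants: 19 hexamer bromide
Product: 22 4-{4-[2-{4-[3,5-dimethoxy-4-(3,4,5-trimethoxyphenoxy)phenoxy]-3,5-dimethoxyphenoxy}-3,4,5-trimethoxyphenoxy]-3,5-dimethoxyphenoxy}-3,5-dimethoxyphenol (hexamer phenol; Ar–OH), via hexamer aryllithium 20 (not isolated), via hexamer lithium trimethoxyborate 21 (not isolated)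
Conditions: n-BuLi (1.05 equiv), THF, −78 °C; B(OMe)3, −78 → 0 °C; AcOH, 30% aq. H2O2, 0 → 25 °C
Reagents that add atoms: hydrogen peroxide OO
Why: One-pot lithiation, borylation and peroxide oxidation is the standard conversion of an aryl bromide into the phenol, with the 1,2-aryl shift from boron to oxygen placing the hydroxyl exactly where the bromine stood, at position 1 of ring B.

Step 11
Reactants: 22 hexamer phenol; 23 methyl 4-chloroacetoacetate (methyl 4-chloro-3-oxobutanoate)
Product: 24 methyl 4-(Ar-oxy)-3-oxobutanoate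
Conditions: NaH (2.2 equiv), THF–DMF, 0 → 25 °C; then aq. NH4Cl
Reagents that add atoms: none
Why: Williamson etherification of an unhindered phenoxide with a 4-chloroacetoacetate is a known route to 4-aryloxyacetoacetates, the second equivalent of base holding the keto ester as its enolate against self-condensation.

Step 12
Reactants: 24 aryloxy keto ester
Product: 25 methyl 4-(Ar-oxy)-3-(trimethylsilyloxy)but-2-enoate
Conditions: Me3SiCl (1.5 equiv), Et3N (1.6 equiv), toluene, 25 °C; filtration under argon
Reagents that add atoms: chlorotrimethylsilane C[Si](C)(C)Cl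
Why: O-silylation of a β-keto ester enol with Me3SiCl and Et3N is the usual first stage in making 1,3-bis(silyloxy)dienes.

Step 13
Reactants: 25 silyl enol ether
Product: 27 1-methoxy-1,3-bis(trimethylsilyloxy)-4-(Ar-oxy)buta-1,3-diene, via lithium dienolate 26 (not isolated)
Conditions: LiN(iPr)2 (1.5 equiv), THF, −78 °C; Me3SiCl, −78 → 20 °C
Reagents that add atoms: chlorotrimethylsilane C[Si](C)(C)Cl
Why: γ-Deprotonation of the silyl enol ether and O-silylation of the dienolate is the standard second stage to 1,3-bis(silyl enol ethers), and 4-aryloxy members of this diene class are known.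

Step 14
Reactants: 27 bis(silyl enol ether); 28 methyl malonyl chloride (methyl 3-chloro-3-oxopropanoate)
Product: 30 dimethyl 4-(Ar-oxy)-3,5-dioxoheptanedioate, via monosilyl enol ether of the acylation product 29 (not isolated)
Conditions: CH2Cl2, −78 → 20 °C; then 1 M HCl
Reagents that add atoms: none
Why: 1,3-Bis(silyl enol ethers) are acylated by acid chlorides at the terminal carbon without added base, and with methyl malonyl chloride this is a known entry to isolable 3,5-dioxoheptanedioates; the aryloxy carbon thus reacts as the nucleophile, so no acylation is needed next to an already enolised centre.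

Step 15
Reactants: 30 dimethyl 4-(Ar-oxy)-3,5-dioxoheptanedioate
Product: 31 methyl 3-(Ar-oxy)-2,4,6-trihydroxybenzoate (heptamer with ring A as its 2-carboxylate)
Conditions: NaOMe (4 equiv), MeOH, argon, 0 → 25 °C; then 1 M HCl, 0 °C
Reagents that add atoms: none
Why: Methoxide first removes the proton on chain carbon 4 between the two ketones, and a second, reversible deprotonation at carbon 2 (equally carbon 6, the chain being symmetric) gives an ester-stabilised carbanion that adds to the ester carbonyl of carbon 7 and expels methoxide, which forms the bond between positions 1 and 2 of ring A. This is a Dieckmann-type Claisen condensation, known for 3,5-dioxoheptanedioates, which give 2,4,6-trihydroxybenzoates. Ring A closes 6-exo-trig as a six-membered carbocycle and threefold enolisation then makes it aromatic. No stereocentre is formed. The step needs C-acylation over O-acylation: a pyranone formed by attack of an enol oxygen on an ester is reopened by methoxide, whereas aromatisation makes the carbocycle irreversible, and every other carbon–carbon closure would give a four-membered ring. Because the aryloxy group already sits on chain carbon 4, the ether between the two flanking hydroxyls of ring A never has to be made on an aromatic ring.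

Step 16
Reactants: 31 heptamer benzoate
Product: 33 CNP0304148.0 (heptadecahydroxy heptamer), via heptamer trihydroxybenzoic acid 32 (not isolated)
Conditions: BBr3 (40 equiv), CH2Cl2, −78 → 25 °C; then H2O, 0 → 50 °C, argon
Reagents that add atoms: none
Why: BBr3 cleaves aryl methyl ethers and the chelated salicylate-type methyl ester while leaving diaryl ethers intact, and the freed 2,4,6-trihydroxybenzoic acid should lose carbon dioxide on gentle warming in water through ipso-protonation of the phloroglucinol ring.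

**Compound list**

1 | 3,4,5-trimethoxyphenylboronic acid | COc1cc(B(O)O)cc(OC)c1OC | starting material
2 | 4-bromo-2,6-dimethoxyphenol | COc1cc(Br)cc(OC)c1O | starting material
3 | 5-bromo-1,3-dimethoxy-2-(3,4,5-trimethoxyphenoxy)benzene (dimer bromide) | COc1cc(Oc2c(OC)cc(Br)cc2OC)cc(OC)c1OC | intermediate
4 | dimer aryllithium (3 with Li for Br) | COc1cc(Oc2c(OC)cc([Li])cc2OC)cc(OC)c1OC | intermediate (not isolated)
5 | dimer lithium triisopropoxyborate | [Li+].COc1cc(Oc2c(OC)cc([B-](OC(C)C)(OC(C)C)OC(C)C)cc2OC)cc(OC)c1OC | intermediate (not isolated)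
6 | [3,5-dimethoxy-4-(3,4,5-trimethoxyphenoxy)phenyl]boronic acid | COc1cc(Oc2c(OC)cc(B(O)O)cc2OC)cc(OC)c1OC | intermediate
7 | 5-bromo-2-[3,5-dimethoxy-4-(3,4,5-trimethoxyphenoxy)phenoxy]-1,3-dimethoxybenzene (GFE bromide) | COc1cc(Oc2c(OC)cc(Oc3c(OC)cc(Br)cc3OC)cc2OC)cc(OC)c1OC | intermediate
8 | trimer aryllithium (7 with Li for Br) | COc1cc(Oc2c(OC)cc(Oc3c(OC)cc([Li])cc3OC)cc2OC)cc(OC)c1OC | intermediate (not isolated)
9 | trimer lithium triisopropoxyborate | [Li+].COc1cc(Oc2c(OC)cc(Oc3c(OC)cc([B-](OC(C)C)(OC(C)C)OC(C)C)cc3OC)cc2OC)cc(OC)c1OC | intermediate (not isolated)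
10 | {4-[3,5-dimethoxy-4-(3,4,5-trimethoxyphenoxy)phenoxy]-3,5-dimethoxyphenyl}boronic acid (GFE boronic acid) | COc1cc(Oc2c(OC)cc(Oc3c(OC)cc(B(O)O)cc3OC)cc2OC)cc(OC)c1OC | intermediate
11 | N,N-dimethyliminium chloride of aldehyde 12 | [Cl-].C[N+](C)=Cc1c(Oc2c(OC)cc(Br)cc2OC)cc(OC)c(OC)c1OC | intermediate (not isolated)
12 | 6-(4-bromo-2,6-dimethoxyphenoxy)-2,3,4-trimethoxybenzaldehyde | O=Cc1c(Oc2c(OC)cc(Br)cc2OC)cc(OC)c(OC)c1OC | intermediate
13 | 6-(4-bromo-2,6-dimethoxyphenoxy)-2,3,4-trimethoxyphenyl formate | O=COc1c(Oc2c(OC)cc(Br)cc2OC)cc(OC)c(OC)c1OC | intermediate (not isolated)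
14 | 6-(4-bromo-2,6-dimethoxyphenoxy)-2,3,4-trimethoxyphenol (ring D phenol) | Oc1c(Oc2c(OC)cc(Br)cc2OC)cc(OC)c(OC)c1OC | intermediate
15 | pentamer bromide (full name in step 7) | COc1cc(Oc2c(OC)cc(Oc3c(OC)cc(Oc4c(OC)c(OC)c(OC)cc4Oc5c(OC)cc(Br)cc5OC)cc3OC)cc2OC)cc(OC)c1OC | intermediate
16 | pentamer aryllithium (15 with Li for Br) | COc1cc(Oc2c(OC)cc(Oc3c(OC)cc(Oc4c(OC)c(OC)c(OC)cc4Oc5c(OC)cc([Li])cc5OC)cc3OC)cc2OC)cc(OC)c1OC | intermediate (not isolated)
17 | pentamer lithium triisopropoxyborate | [Li+].COc1cc(Oc2c(OC)cc(Oc3c(OC)cc(Oc4c(OC)c(OC)c(OC)cc4Oc5c(OC)cc([B-](OC(C)C)(OC(C)C)OC(C)C)cc5OC)cc3OC)cc2OC)cc(OC)c1OC | intermediate (not isolated)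
18 | pentamer boronic acid (15 with B(OH)2 for Br) | COc1cc(Oc2c(OC)cc(Oc3c(OC)cc(Oc4c(OC)c(OC)c(OC)cc4Oc5c(OC)cc(B(O)O)cc5OC)cc3OC)cc2OC)cc(OC)c1OC | intermediate
19 | hexamer bromide (Ar–Br; full name in step 9) | COc1cc(Oc2c(OC)cc(Oc3c(OC)cc(Oc4c(OC)c(OC)c(OC)cc4Oc5c(OC)cc(Oc6c(OC)cc(Br)cc6OC)cc5OC)cc3OC)cc2OC)cc(OC)c1OC | intermediate
20 | hexamer aryllithium (Ar–Li) | COc1cc(Oc2c(OC)cc(Oc3c(OC)cc(Oc4c(OC)c(OC)c(OC)cc4Oc5c(OC)cc(Oc6c(OC)cc([Li])cc6OC)cc5OC)cc3OC)cc2OC)cc(OC)c1OC | intermediate (not isolated)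
21 | hexamer lithium trimethoxyborate | [Li+].COc1cc(Oc2c(OC)cc(Oc3c(OC)cc(Oc4c(OC)c(OC)c(OC)cc4Oc5c(OC)cc(Oc6c(OC)cc([B-](OC)(OC)OC)cc6OC)cc5OC)cc3OC)cc2OC)cc(OC)c1OC | intermediate (not isolated)
22 | hexamer phenol (Ar–OH; full name in step 10) | COc1cc(Oc2c(OC)cc(Oc3c(OC)cc(Oc4c(OC)c(OC)c(OC)cc4Oc5c(OC)cc(Oc6c(OC)cc(O)cc6OC)cc5OC)cc3OC)cc2OC)cc(OC)c1OC | intermediate
23 | methyl 4-chloroacetoacetate | COC(=O)CC(=O)CCl | starting material
24 | methyl 4-(Ar-oxy)-3-oxobutanoate | COc1cc(Oc2c(OC)cc(Oc3c(OC)cc(Oc4c(OC)c(OC)c(OC)cc4Oc5c(OC)cc(Oc6c(OC)cc(OCC(=O)CC(=O)OC)cc6OC)cc5OC)cc3OC)cc2OC)cc(OC)c1OC | intermediate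
25 | methyl 4-(Ar-oxy)-3-(trimethylsilyloxy)but-2-enoate (E/Z mixture) | COc1cc(Oc2c(OC)cc(Oc3c(OC)cc(Oc4c(OC)c(OC)c(OC)cc4Oc5c(OC)cc(Oc6c(OC)cc(OCC(O[Si](C)(C)C)=CC(=O)OC)cc6OC)cc5OC)cc3OC)cc2OC)cc(OC)c1OC | intermediate
26 | lithium dienolate of 25 (isomer mixture) | COc1cc(Oc2c(OC)cc(Oc3c(OC)cc(Oc4c(OC)c(OC)c(OC)cc4Oc5c(OC)cc(Oc6c(OC)cc(OC=C(O[Si](C)(C)C)C=C(OC)O[Li])cc6OC)cc5OC)cc3OC)cc2OC)cc(OC)c1OC | intermediate (not isolated)
27 | 1-methoxy-1,3-bis(trimethylsilyloxy)-4-(Ar-oxy)buta-1,3-diene (isomer mixture) | COc1cc(Oc2c(OC)cc(Oc3c(OC)cc(Oc4c(OC)c(OC)c(OC)cc4Oc5c(OC)cc(Oc6c(OC)cc(OC=C(O[Si](C)(C)C)C=C(OC)O[Si](C)(C)C)cc6OC)cc5OC)cc3OC)cc2OC)cc(OC)c1OC | intermediate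
28 | methyl malonyl chloride | COC(=O)CC(Cl)=O | starting material
29 | dimethyl 4-(Ar-oxy)-5-oxo-3-(trimethylsilyloxy)hept-2-enedioate (racemic, E/Z mixture) | COc1cc(Oc2c(OC)cc(Oc3c(OC)cc(Oc4c(OC)c(OC)c(OC)cc4Oc5c(OC)cc(Oc6c(OC)cc(OC(C(=O)CC(=O)OC)C(O[Si](C)(C)C)=CC(=O)OC)cc6OC)cc5OC)cc3OC)cc2OC)cc(OC)c1OC | intermediate (not isolated)
30 | dimethyl 4-(Ar-oxy)-3,5-dioxoheptanedioate | COc1cc(Oc2c(OC)cc(Oc3c(OC)cc(Oc4c(OC)c(OC)c(OC)cc4Oc5c(OC)cc(Oc6c(OC)cc(OC(C(=O)CC(=O)OC)C(=O)CC(=O)OC)cc6OC)cc5OC)cc3OC)cc2OC)cc(OC)c1OC | intermediate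
31 | methyl 3-(Ar-oxy)-2,4,6-trihydroxybenzoate | COc1cc(Oc2c(OC)cc(Oc3c(OC)cc(Oc4c(OC)c(OC)c(OC)cc4Oc5c(OC)cc(Oc6c(OC)cc(Oc7c(O)cc(O)c(C(=O)OC)c7O)cc6OC)cc5OC)cc3OC)cc2OC)cc(OC)c1OC | intermediate
32 | 2,4,6-trihydroxybenzoic acid form of the fully demethylated heptamer (carboxyl at position 2 of ring A) | Oc1cc(O)c(Oc2cc(O)c(Oc3cc(O)c(Oc4cc(O)c(O)c(O)c4Oc4cc(O)c(Oc5cc(O)c(Oc6cc(O)c(O)c(O)c6)c(O)c5)c(O)c4)c(O)c3)c(O)c2)c(O)c1C(=O)O | intermediate (not isolated)
33 | CNP0304148.0 | Oc1cc(O)c(Oc2cc(O)c(Oc3cc(O)c(Oc4cc(O)c(O)c(O)c4Oc4cc(O)c(Oc5cc(O)c(Oc6cc(O)c(O)c(O)c6)c(O)c5)c(O)c4)c(O)c3)c(O)c2)c(O)c1 | target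

**Step count**

Total: 16 steps. Longest linear sequence: 14 steps (steps 1, 2, 3, 4, 7, 8, 9, 10, 11, 12, 13, 14, 15, 16); the branch through steps 5 and 6 joins at step 7.

**Steps most likely to fail**

Step 7. The phenol oxygen on ring D is flanked by a methoxy group and a bulky aryloxy group, so O-arylation may be slow enough for protodeboronation and oxidative homocoupling to consume the GFE boronic acid. The fallback sets out from 7 and returns at 15. Bromide 7 would be converted by an aromatic Finkelstein reaction (NaI, CuI cat., N,N′-dimethylethane-1,2-diamine, dioxane, 110 °C) into the GFE iodide F1. F1 would then be coupled with phenol 14 in an Ullmann ether synthesis (CuI cat., picolinic acid, K3PO4, DMSO, 80 °C), conditions made for hindered phenols, with the preference of the copper catalyst for the aryl iodide over the electron-rich bromide of ring C keeping the bromine of 14 in place.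

Step 14. Acylation at the diene terminus that carries the aryloxy group may be sluggish, so that desilylation back to 24 or O-acylation competes. The fallback sets out from 22 and returns at 30, forming the bond between the aryl oxygen and chain carbon 4 last instead of the bond between chain carbons 4 and 5. Dimethyl 3,5-dioxoheptanedioate F2 would be made from the commercial bis(silyl enol ether) of methyl acetoacetate and 28, the parent case of this acylation. Regitz diazo transfer (4-acetamidobenzenesulfonyl azide, one equivalent, Et3N, MeCN) at its most acidic methylene, carbon 4 between the ketones, would give dimethyl 4-diazo-3,5-dioxoheptanedioate F3. Rh2(OAc)4 (cat., CH2Cl2, 25 °C) would then insert the carbenoid into the O–H bond of phenol 22.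

Step 16. Cleavage of fourteen ethers and one ester in a single operation may stop at partly methylated products, and the free polyphenol may oxidise in air during work-up and chromatography. The fallback sets out from 31 and returns at 33, separating the events and purifying a protected form. Hot aqueous KOH under argon followed by acidification would hydrolyse and decarboxylate 31 to 2-(Ar-oxy)benzene-1,3,5-triol F4. AlCl3 and EtSH (CH2Cl2, 0 → 25 °C) would cleave the methyl ethers, and the crude polyphenol would be acetylated at once (Ac2O, pyridine) to the heptadecaacetate F5, which is stable to air and silica. Methanolysis with HCl in MeOH under argon would then release 33.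

**Further compounds**

F1 | step 7 | 5-iodo-2-[3,5-dimethoxy-4-(3,4,5-trimethoxyphenoxy)phenoxy]-1,3-dimethoxybenzene (GFE iodide) | COc1cc(Oc2c(OC)cc(Oc3c(OC)cc(I)cc3OC)cc2OC)cc(OC)c1OC
F2 | step 14 | dimethyl 3,5-dioxoheptanedioate | COC(=O)CC(=O)CC(=O)CC(=O)OC
F3 | step 14 | dimethyl 4-diazo-3,5-dioxoheptanedioate | COC(=O)CC(=O)C(=[N+]=[N-])C(=O)CC(=O)OC
F4 | step 16 | 2-(Ar-oxy)benzene-1,3,5-triol (ring A free, fourteen methyl ethers kept) | COc1cc(Oc2c(OC)cc(Oc3c(OC)cc(Oc4c(OC)c(OC)c(OC)cc4Oc5c(OC)cc(Oc6c(OC)cc(Oc7c(O)cc(O)cc7O)cc6OC)cc5OC)cc3OC)cc2OC)cc(OC)c1OC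
F5 | step 16 | heptadecaacetate of 33 | CC(=O)Oc1cc(OC(C)=O)c(Oc2cc(OC(C)=O)c(Oc3cc(OC(C)=O)c(Oc4cc(OC(C)=O)c(OC(C)=O)c(OC(C)=O)c4Oc4cc(OC(C)=O)c(Oc5cc(OC(C)=O)c(Oc6cc(OC(C)=O)c(OC(C)=O)c(OC(C)=O)c6)c(OC(C)=O)c5)c(OC(C)=O)c4)c(OC(C)=O)c3)c(OC(C)=O)c2)c(OC(C)=O)c1
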